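Readings and results are calculated from invented constants; scatter was added.

**The task.** 6 questions stand below, and we mean to answer them with one straight line.

the same everywhere: starting material 1.5 M
- summer: partner 2 equiv; initiator 7 mol%; run made earlier
- dawn: partner 2 equiv; initiator 16 mol%; run made earlier
- south-west: partner 2.00 equiv; initiator 10 mol%; time 20 min
- north-west: partner 2.00 equiv; initiator 6.2 mol%; time 20 min
- north: partner 2.00 equiv; initiator 8.1 mol%; time 20 min

| run | time / min | over-reaction product / % | target / % | starting material / % | first chain carrier / % |
|---|---|---|---|---|---|
| summer | 0.833 | 12.0 | 87.8 | 0.2 | 0 |
| summer | 2.50 | 21.6 | 79.5 | 0.6 | 0.8 |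
| summer | 5.00 | 28.1 | 72.3 | 0 | 0 |
| summer | 8.00 | 34.9 | 64.4 | 0 | 0.3 |
| summer | 10.0 | 39.4 | 60.1 | 0 | 0 |
| dawn | 0.833 | 11.6 | 88.1 | 0 | 0 |
| dawn | 2.50 | 21.1 | 78.6 | 0.3 | 0 |
| dawn | 5.00 | 30.0 | 71.1 | 0 | 0 |
| dawn | 8.00 | 36.8 | 64.6 | 0.3 | 0 |
| dawn | 10.0 | 39.8 | 60.0 | 0.8 | 0 |

(scatter of a reading: 0.5 percentage points)

* which of these there is most of at the end, counted by the starting material in it, south-west (starting material / first chain carrier / target / over-reaction product)
* which of these there is most of at the end, counted by the starting material in it, north-west (starting material / first chain carrier / target / over-reaction product)
* which of these there is most of at the end, counted by the starting material in it, north (starting material / first chain carrier / target / over-reaction product)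
* amount of the one of these that there is most of at the end, in percent of the starting material charged, south-west
* amount of the one of these that there is most of at the end, in percent of the starting material charged, north-west
* amount of the one of these that there is most of at the end, in percent of the starting material charged, north



**First instants.** At the first reading of the summer run, 0.833 min, starting material, the limiting reagent against 2 equiv of partner, reads 0.2%. Target already reads 87.8% and over-reaction product 12.0%. The fast step lies behind us before we can watch it.

**The middle.** Target now falls and over-reaction product rises, their sum reading 99.5% at 10.0 min. If each over-reaction product takes one target and one more partner, the partner left, counted on the starting material charged, equals the target fraction. The rate then goes as that fraction squared, a second-order decay. One over the target fraction climbs per minute by 0.0573 min⁻¹ in the summer run and 0.0580 min⁻¹ in the dawn run, which agree across 7 mol% and 16 mol% of initiator. Their mean, 0.0576 min⁻¹, we call the decay slope: the rise of one over the target fraction per minute.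

**The end.** Carried from the first summer reading, our line reaches 2, where target and over-reaction product cross, at 15.8 min, earlier than 20 min. At 20 min it gives target 44.6% and over-reaction product 55.4%. We take this for the three flasks, though north-west's 6.2 mol% of initiator lies just below the tested range.

**The forecast.** It names over-reaction product in south-west at 55.5% (52.5% to 58.5%), over-reaction product in north-west at 55.5% (51.5% to 58.5%), and over-reaction product in north at 55.5% (52.5% to 58.5%), holding that “rate does not depend on initiator here”. Our own figure, 55.4%, stands beside its 55.5%.

**The result.** The flasks give over-reaction product at 55.0% in south-west, 54.9% in north-west and 55.0% in north.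

    2 first chain carrier → ended chains (k = 5.30 × 10⁶ M⁻¹ s⁻¹)
    starting material + initiating radical → capped initiator + first chain carrier (k = 64500 M⁻¹ s⁻¹)
    starting material + second chain carrier → by-product + first chain carrier (k = 1890 M⁻¹ s⁻¹)
    first chain carrier → ended carrier (k = 56.0 s⁻¹)
    partner ⇌ dormant form (K = 3.40, k = 0.0181 s⁻¹)
    initiator → 2 initiating radical (k = 0.00221 s⁻¹)
    partner + first chain carrier → target + second chain carrier (k = 27700 M⁻¹ s⁻¹)
    crystals ⇌ by-product, rate k8*(cs8 - [by-product]) while solid is left; crystals form when [by-product] > cs8 (solubility = 1.00 M, k = 0.115 s⁻¹)
    partner + target → over-reaction product (k = 0.00292 M⁻¹ s⁻¹)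

**The partner.** The decay slope landed 0.50 percentage points from north-west. There, at 20.0 min, partner counted on the starting material charged stands as 35.6% dormant form against 9.64% free, together 45.3%, beside target at 44.9%.

**A thinner flask.** With 0.60 M of starting material and north-west's recipe, we scale the slope with the concentration to 0.0231 min⁻¹, and the same line gives target 63.3%. That flask gives 66.3% target and 33.3% over-reaction product: most of its starting material stands as target, where in north-west it stands as over-reaction product.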